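The ten-membered ring is not closed but uncovered. C3 (ketone) and C8 (lactone oxygen) are 1,6-related across the carbocycle, so a C3–C8 bond turns C1–C10 into two fused six-membered rings: ring A (C3–C8, from (R)-carvone, carrying C4–C7) and ring B (C8–C9–C10–C1–C2–C3, with the C10 methyl from the hydroxy ester 1). Ozonolysis of the tetrasubstituted C3=C8 ring-fusion alkene of octalin 24 releases the 3,8-dione 26 in one operation with five stereocentres in place. In 24 the C7 branch already carries an allylic benzoate, which deactivates the only other alkene toward ozone and pre-installs the lactone oxygen; C4–C6 are triethylsilyl ethers.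

Key step: step 17

Remark (locants): target numbering is used for every intermediate (carbocycle C1–C10; C11, C12, C13 = lactone branch; C14 on C10, C15 on C4). β = toward the viewer when the ring is drawn with locants rising clockwise, α = away. The target is 4β-OH, 5α-O, 6β-O, 7β-C11, 8α-O, 10β-CH3, 1α,2α-epoxide.
Remark (stereochemical check): C4, C5, C6, C7 and C10 of 24 and 26 have the configurations of the target; C7 is C5 of (R)-carvone, and C10 comes from the (R)-ester 1 with its CH2OH carbon becoming C9.
Remark (transient centres): C8 of 25, C12 of 32, the selenium of 13 and the enol ether geometry of 29 are left undefined, because they are lost in the same step.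

Step 1
Reactants: 1 methyl (R)-3-hydroxy-2-methylpropanoate
Product: 2 silyl ether of 1
Conditions: t-BuPh2SiCl, imidazole, DMF, 0 → 23 °C
Reagents that add atoms: tert-butyl(chloro)diphenylsilane, CC(C)(C)[Si](Cl)(c1ccccc1)c1ccccc1
Why: Imidazole-promoted O-silylation of the primary alcohol masks it for the hydride and ylide steps and does not involve the stereocentre.

Step 2
Reactants: 2 silyl ether of 1
Product: 3 aldehyde
Conditions: i-Bu2AlH, CH2Cl2, −78 °C; aq. potassium sodium tartrate
Reagents that add atoms: none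
Why: Partial ester reduction: at −78 °C the aluminium hemiacetal survives until work-up and then releases the aldehyde, whose α-stereocentre should hold if it is used cold and without chromatography.

Step 3
Reactants: 3 aldehyde
Product: 4 terminal alkene
Conditions: Ph3PCH3Br, n-BuLi, THF, 0 °C; then 3, −78 → 23 °C
Reagents that add atoms: methyltriphenylphosphonium bromide, C[P+](c1ccccc1)(c1ccccc1)c1ccccc1.[Br-]
Why: Wittig methylenation with the non-stabilised ylide is fast at low temperature and should outrun enolisation of the α-branched aldehyde, so the future C10 centre is retained.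

Step 4
Reactants: 4 terminal alkene
Product: 5 (S)-2-methylbut-3-en-1-ol
Conditions: Bu4NF, THF, 23 °C; distillation
Reagents that add atoms: none
Why: Fluoride-induced desilylation frees the primary alcohol, which is volatile and is isolated by distillation.

Step 5
Reactants: 5 (S)-2-methylbut-3-en-1-ol; 6 (R)-(−)-carvone
Product: 9 alkylated carvone, via alkyl triflate 7 (not isolated), via lithium dienolate 8 (not isolated)
Conditions: 5: Tf2O, 2,6-lutidine, CH2Cl2, −78 °C; 6: LiN(i-Pr)2, THF, −78 °C; combine, −78 → −40 °C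
Reagents that add atoms: none
Why: Enolate alkylation: kinetic α′-deprotonation of carvone at C8 gives the cross-conjugated dienolate, which displaces the primary triflate by SN2 at low temperature (a β-branched iodide with an allylic β-hydrogen would be prone to E2); the electrophile enters anti to the neighbouring 7β-isopropenyl group to give the 8α-chain, and C10 is carried over from 1.

Step 6
Reactants: 9 alkylated carvone
Product: 10 allylic alcohol
Conditions: NaBH4, CeCl3·7H2O, MeOH, −78 → −20 °C
Reagents that add atoms: none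
Why: Luche reduction: hydride adds 1,2 and axially, as in the reduction of carvone to cis-carveol, giving the equatorial 3β-alcohol (cis to the C7 isopropenyl, trans to the C8 chain) that steers the next step.

Step 7
Reactants: 10 allylic alcohol
Product: 11 epoxy alcohol
Conditions: VO(acac)2 (cat.), t-BuOOH, CH2Cl2, 0 °C
Reagents that add atoms: tert-butyl hydroperoxide, CC(C)(C)OO
Why: Hydroxyl-directed epoxidation: the vanadium alkoxide delivers oxygen to the C4=C5 face syn to the 3β-hydroxyl and leaves the two non-allylic alkenes alone, which sets C4 (4β-O, 4α-CH3) and the β-epoxide.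

Step 8
Reactants: 11 epoxy alcohol
Product: 14 allylic diol, via hydroxy selenide 12 (not isolated), via selenoxide 13 (not isolated)
Conditions: PhSeSePh, NaBH4, EtOH, 78 °C; then H2O2 (30% aq.), THF, 0 → 23 °C
Reagents that add atoms: none
Why: Epoxide-to-allylic-alcohol transposition: the selenide opens the epoxide trans-diaxially at the secondary C5 from the α-face, and the selenoxide then eliminates syn toward C6 (C4 has no hydrogen), leaving the tertiary 4β-alcohol untouched and a C5=C6 alkene.

Step 9
Reactants: 14 allylic diol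
Product: 15 epoxy diol
Conditions: VO(acac)2 (cat.), t-BuOOH, CH2Cl2, 0 → 23 °C
Reagents that add atoms: tert-butyl hydroperoxide, CC(C)(C)OO
Why: Hydroxyl-directed epoxidation: the tertiary allylic 4β-hydroxyl and the homoallylic 3β-hydroxyl bind vanadium and deliver oxygen to the β-face of C5=C6, chemoselectively over the isopropenyl and vinyl groups.

Step 10
Reactants: 15 epoxy diol
Product: 16 epoxy hydroxy ketone
Conditions: IBX, EtOAc, 70 °C
Reagents that add atoms: none
Why: 2-Iodoxybenzoic acid oxidises the only secondary alcohol (C3) to the ketone without cleaving the 3,4-glycol or touching the tertiary alcohol, the epoxide or the alkenes.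

Step 11
Reactants: 16 epoxy hydroxy ketone
Product: 17 trihydroxy ketone
Conditions: HClO4 (cat.), THF/H2O, 0 → 23 °C
Reagents that add atoms: water, O
Why: Acid-catalysed epoxide hydrolysis under Fürst–Plattner (trans-diaxial) control: with the C7 and C8 carbon substituents held equatorial, water should attack C5 axially from the α-face, giving 5α-OH while C6 keeps its 6β-oxygen; the α-epoxide would give the same diaxial diol, so the step is stereoconvergent.

Step 12
Reactants: 17 trihydroxy ketone
Product: 18 tris(triethylsilyl) ether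
Conditions: Et3SiOTf, 2,6-lutidine, CH2Cl2, −78 → 23 °C
Reagents that add atoms: triethylsilyl trifluoromethanesulfonate, CC[Si](CC)(CC)OS(=O)(=O)C(F)(F)F
Why: Silyl triflate with a hindered base caps the two secondary and the tertiary hydroxyl in one operation; triethylsilyl ethers tolerate base, zerovalent palladium, ozone and hydride and are removed by fluoride at the end.

Step 13
Reactants: 18 tris(triethylsilyl) ether
Product: 20 enol triflate, via potassium enolate 19 (not isolated)
Conditions: KN(SiMe3)2, THF, −78 °C; then PhNTf2, −78 → 0 °C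
Reagents that add atoms: N-phenylbis(trifluoromethanesulfonimide), FC(F)(F)S(=O)(=O)N(c1ccccc1)S(=O)(=O)C(F)(F)F
Why: Enol triflate formation: C4 is quaternary, so the ketone can enolise only toward C8, and O-sulfonylation fixes the future C3=C8 double bond regiospecifically while erasing the C8 centre.

Step 14
Reactants: 20 enol triflate
Product: 21 allylic chloride
Conditions: Ca(OCl)2, solid CO2, CH2Cl2/H2O, 0 °C
Reagents that add atoms: calcium hypochlorite, [Ca+2].[O-]Cl.[O-]Cl
Why: Ene-type allylic chlorination by hypochlorous acid picks the electron-rich 1,1-disubstituted isopropenyl alkene (the vinyl group and the enol triflate are far less nucleophilic) and gives the 3-chloroprop-1-en-2-yl branch.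

Step 15
Reactants: 21 allylic chloride
Product: 22 allylic benzoate
Conditions: PhCO2Na, NaI (cat.), DMF, 50 °C
Reagents that add atoms: sodium benzoate, [Na+].[O-]C(=O)c1ccccc1
Why: SN2 displacement of the primary allylic chloride installs the future lactone oxygen as an ester that makes C11=C13 electron-poor toward 9-BBN and ozone and later serves as the leaving group.

Step 16
Reactants: 22 allylic benzoate
Product: 24 octalin precursor, via alkylborane 23 (not isolated)
Conditions: 9-BBN, THF, 0 → 23 °C; then Pd(dppf)Cl2, AsPh3, Cs2CO3, DMF/H2O, 23 °C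
Reagents that add atoms: none
Why: Hydroboration followed by intramolecular B-alkyl Suzuki–Miyaura coupling: 9-BBN should add to the unhindered vinyl group rather than the hindered, deactivated 1,1-disubstituted alkene, and the primary alkylborane couples with the enol triflate to close ring B at C2–C3 with the double bond left at C3=C8; ionisation of the symmetrical allylic benzoate by zerovalent palladium is degenerate and slow at room temperature.

Step 17
Reactants: 24 octalin precursor
Product: 26 ten-membered 3,8-dione, via methoxy hydroperoxide 25 (not isolated)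
Conditions: O3, CH2Cl2/MeOH, NaHCO3, Sudan Red 7B, −78 °C; then Me2S, −78 → 23 °C
Reagents that add atoms: ozone, [O-][O+]=O
Why: Ozonolysis (1,3-dipolar cycloaddition of ozone, cycloreversion, trapping of the carbonyl oxide by methanol, reduction of the hydroperoxide by Me2S); the closest known case is the cleavage of the parent ring-fusion octalin to cyclodecane-1,6-dione through the same kind of methoxy hydroperoxide. The ten-membered ring arises by fragmentation of the bond shared by rings A and B, a ring expansion and not an end-to-end closure, so no medium-ring cyclisation entropy is paid. No stereocentre is created; C4, C5, C6, C7 and C10 were set on chair cyclohexanes and are carried over. The step needs chemoselectivity for C3=C8 over C11=C13, and the substrate secures it: C3=C8 is the only tetraalkyl alkene, C11=C13 is deactivated by its allylic benzoate, and the dye marks the end point. The primary ozonide is expected to open with the carbonyl oxide on C8, away from the electron-withdrawing C4 silyloxy group. Bicarbonate buffering, −78 °C and a neutral reductive quench should keep the 1,6-dione from transannular aldolisation and keep C7 (α to the C8 ketone and allylic) from epimerising or moving into conjugation.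

Step 18
Reactants: 26 ten-membered 3,8-dione
Product: 27 8α-alcohol
Conditions: (S)-2-methyl-CBS-oxazaborolidine, catecholborane, toluene, −78 °C
Reagents that add atoms: none
Why: Corey–Bakshi–Shibata reduction: the oxazaborolidine binds the less hindered C8 ketone (C3 is flanked by quaternary C4) with the branched C7 side as the large group, so the (S)-catalyst should deliver hydride to give the (8R), 8α-alcohol under reagent control; catecholborane does not hydroborate the alkene or reduce the ester at −78 °C.

Step 19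
Reactants: 27 8α-alcohol
Product: 28 cyclic allyl ether
Conditions: Pd(PPh3)4 (cat.), Et3N, THF, 50 °C
Reagents that add atoms: none
Why: Tsuji–Trost allylic etherification: zerovalent palladium ionises the allylic benzoate and the neighbouring 8α-hydroxyl closes the 3-methylenetetrahydrofuran (O–C12) with retention at C8, which ties up the hydroxyl against transannular hemiketal formation and conjugate addition without creating a Michael acceptor.

Step 20
Reactants: 28 cyclic allyl ether
Product: 30 Z-enone, via silyl enol ether 29 (not isolated)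
Conditions: Me3SiOTf, Et3N, CH2Cl2, −78 → 0 °C; then Pd(OAc)2, MeCN, 23 °C
Reagents that add atoms: none
Why: Saegusa–Ito dehydrogenation: enolisation can only go toward C2 because C4 is quaternary, and β-hydride elimination from the divalent palladium enolate within the ten-membered ring is expected to give the less strained Z-enone.

Step 21
Reactants: 30 Z-enone
Product: 31 epoxy ketone
Conditions: H2O2 (30% aq.), NaOH, MeOH/THF, 0 °C
Reagents that add atoms: hydrogen peroxide, OO
Why: Weitz–Scheffer nucleophilic epoxidation: hydroperoxide adds to C1 of the only Michael acceptor and the enolate should close the oxirane before the ring bond rotates, so the Z-enone gives the cis-epoxide; attack is expected on the α-face, anti to the 10β-methyl next to C1 and away from the 4β-silyloxy group, which sets C1 and C2.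

Step 22
Reactants: 31 epoxy ketone
Product: 33 lactone, via lactol 32 (not isolated)
Conditions: CrO3·2py (excess), CH2Cl2, 23 °C
Reagents that add atoms: chromium trioxide (as its bis-pyridine complex), O=[Cr](=O)=O
Why: Allylic oxidation of the cyclic allyl ether with Collins reagent: the C12 methylene is both allylic and α to oxygen, so hexavalent chromium should oxidise it through the lactol to the α-methylene-γ-butyrolactone while the silyl ethers and the epoxy ketone are left alone.

Step 23
Reactants: 33 lactone
Product: 34 triol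
Conditions: HF·pyridine, pyridine, THF, 0 → 23 °C
Reagents that add atoms: none
Why: Fluoride-mediated desilylation with buffered HF·pyridine removes the three triethylsilyl groups under conditions that α-methylene lactones and epoxy ketones tolerate.

Step 24
Reactants: 34 triol
Product: 35 target CNP0253228.1
Conditions: (E)-crotonic anhydride, DMAP, pyridine, CH2Cl2, 0 → 23 °C
Reagents that add atoms: (E)-but-2-enoic anhydride, C/C=C/C(=O)OC(=O)/C=C/C
Why: DMAP-catalysed acylation should esterify the two secondary hydroxyls at C5 and C6 but not the tertiary 4β-hydroxyl next to the ketone, and the anhydride (no ketene pathway) keeps the E-crotonate geometry.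

Compound list

1 | methyl (R)-3-hydroxy-2-methylpropanoate | C[C@H](CO)C(=O)OC | starting material
2 | methyl (R)-3-[(tert-butyldiphenylsilyl)oxy]-2-methylpropanoate | C[C@H](CO[Si](c1ccccc1)(c1ccccc1)C(C)(C)C)C(=O)OC | intermediate
3 | (R)-3-[(tert-butyldiphenylsilyl)oxy]-2-methylpropanal | C[C@H](CO[Si](c1ccccc1)(c1ccccc1)C(C)(C)C)C=O | intermediate
4 | tert-butyl{[(2S)-2-methylbut-3-en-1-yl]oxy}diphenylsilane | C[C@H](CO[Si](c1ccccc1)(c1ccccc1)C(C)(C)C)C=C | intermediate
5 | (S)-2-methylbut-3-en-1-ol | C[C@H](CO)C=C | intermediate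
6 | (R)-(−)-carvone | CC1=CC[C@@H](C(C)=C)CC1=O | starting material
7 | (2S)-2-methylbut-3-en-1-yl trifluoromethanesulfonate (formed in the flask) | C[C@H](COS(=O)(=O)C(F)(F)F)C=C | intermediate
8 | lithium α′-dienolate of (R)-carvone (C3 enolate oxygen, C3=C8 and C4=C5; formed in the flask) | [Li]OC1=C[C@H](C(C)=C)CC=C1C | intermediate
9 | (5R,6S)-2-methyl-6-[(2R)-2-methylbut-3-en-1-yl]-5-(prop-1-en-2-yl)cyclohex-2-en-1-one (target locants: 3-oxo, 4-ene, 7β-isopropenyl, 8α-chain C9–C10(C14)–C1=C2) | O=C1[C@@H](C[C@@H](C)C=C)[C@H](C(C)=C)CC=C1C | intermediate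
10 | 3β-alcohol of 9 (3β-OH cis to 7β-isopropenyl, trans to the 8α-chain) | O[C@@H]1[C@@H](C[C@@H](C)C=C)[C@H](C(C)=C)CC=C1C | intermediate
11 | 4β,5β-epoxy-3β-alcohol (4α-methyl) | O[C@@H]1[C@@H](C[C@@H](C)C=C)[C@H](C(C)=C)C[C@@H]2O[C@]12C | intermediate
12 | 3β,4β-dihydroxy-5α-(phenylselanyl) compound (4α-methyl; formed in the flask) | O[C@@H]1[C@@H](C[C@@H](C)C=C)[C@H](C(C)=C)C[C@@H]([Se]c2ccccc2)[C@]1(C)O | intermediate
13 | selenoxide of 12 (selenium not defined; formed in the flask) | O[C@@H]1[C@@H](C[C@@H](C)C=C)[C@H](C(C)=C)C[C@@H]([Se](=O)c2ccccc2)[C@]1(C)O | intermediate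
14 | 5-ene-3β,4β-diol (4α-methyl, 7β-isopropenyl, 8α-chain) | O[C@@H]1[C@@H](C[C@@H](C)C=C)[C@H](C(C)=C)C=C[C@]1(C)O | intermediate
15 | 5β,6β-epoxy-3β,4β-diol | O[C@@H]1[C@@H](C[C@@H](C)C=C)[C@H](C(C)=C)[C@@H]2O[C@@H]2[C@]1(C)O | intermediate
16 | 5β,6β-epoxy-4β-hydroxy-3-one | O=C1[C@@H](C[C@@H](C)C=C)[C@H](C(C)=C)[C@@H]2O[C@@H]2[C@]1(C)O | intermediate
17 | 4β,5α,6β-trihydroxy-3-one (4α-methyl, 7β-isopropenyl, 8α-chain) | O=C1[C@@H](C[C@@H](C)C=C)[C@H](C(C)=C)[C@H](O)[C@@H](O)[C@]1(C)O | intermediate
18 | 4β,5α,6β-tris(triethylsilyloxy)-3-one | O=C1[C@@H](C[C@@H](C)C=C)[C@H](C(C)=C)[C@H](O[Si](CC)(CC)CC)[C@@H](O[Si](CC)(CC)CC)[C@]1(C)O[Si](CC)(CC)CC | intermediate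
19 | potassium 3(8)-enolate of 18 (formed in the flask) | [K]OC1=C(C[C@@H](C)C=C)[C@H](C(C)=C)[C@H](O[Si](CC)(CC)CC)[C@@H](O[Si](CC)(CC)CC)[C@]1(C)O[Si](CC)(CC)CC | intermediate
20 | 3(8)-enol trifluoromethanesulfonate of 18 | FC(F)(F)S(=O)(=O)OC1=C(C[C@@H](C)C=C)[C@H](C(C)=C)[C@H](O[Si](CC)(CC)CC)[C@@H](O[Si](CC)(CC)CC)[C@]1(C)O[Si](CC)(CC)CC | intermediate
21 | enol triflate with 7β-(3-chloroprop-1-en-2-yl) branch | FC(F)(F)S(=O)(=O)OC1=C(C[C@@H](C)C=C)[C@H](C(CCl)=C)[C@H](O[Si](CC)(CC)CC)[C@@H](O[Si](CC)(CC)CC)[C@]1(C)O[Si](CC)(CC)CC | intermediate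
22 | enol triflate with 7β-[3-(benzoyloxy)prop-1-en-2-yl] branch | FC(F)(F)S(=O)(=O)OC1=C(C[C@@H](C)C=C)[C@H](C(COC(=O)c2ccccc2)=C)[C@H](O[Si](CC)(CC)CC)[C@@H](O[Si](CC)(CC)CC)[C@]1(C)O[Si](CC)(CC)CC | intermediate
23 | C2-(9-borabicyclo[3.3.1]nonan-9-yl) adduct of 22 (formed in the flask) | FC(F)(F)S(=O)(=O)OC1=C(C[C@@H](C)CCB2C3CCCC2CCC3)[C@H](C(COC(=O)c2ccccc2)=C)[C@H](O[Si](CC)(CC)CC)[C@@H](O[Si](CC)(CC)CC)[C@]1(C)O[Si](CC)(CC)CC | intermediate
24 | octalin (rings A and B fused at C3=C8): 4β,5α,6β-tris(triethylsilyloxy)-4α,10β-dimethyl-7β-[3-(benzoyloxy)prop-1-en-2-yl] | C1[C@@H](C)CCC2=C1[C@H](C(COC(=O)c3ccccc3)=C)[C@H](O[Si](CC)(CC)CC)[C@@H](O[Si](CC)(CC)CC)[C@]2(C)O[Si](CC)(CC)CC | intermediate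
25 | ten-membered 3-oxo-8-hydroperoxy-8-methoxy compound (C8 not defined; formed in the flask) | COC1(OO)C[C@@H](C)CCC(=O)[C@@](C)(O[Si](CC)(CC)CC)[C@H](O[Si](CC)(CC)CC)[C@@H](O[Si](CC)(CC)CC)[C@H]1C(COC(=O)c2ccccc2)=C | intermediate
26 | ten-membered 3,8-dione: 4β,5α,6β-tris(triethylsilyloxy)-4α,10β-dimethyl-7β-[3-(benzoyloxy)prop-1-en-2-yl]cyclodecane-3,8-dione (target locants) | O=C1C[C@@H](C)CCC(=O)[C@@](C)(O[Si](CC)(CC)CC)[C@H](O[Si](CC)(CC)CC)[C@@H](O[Si](CC)(CC)CC)[C@H]1C(COC(=O)c2ccccc2)=C | intermediate
27 | (8R)-8α-hydroxy-3-ketone of 26 | O[C@@H]1C[C@@H](C)CCC(=O)[C@@](C)(O[Si](CC)(CC)CC)[C@H](O[Si](CC)(CC)CC)[C@@H](O[Si](CC)(CC)CC)[C@H]1C(COC(=O)c2ccccc2)=C | intermediate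
28 | 8α,12-ether: 3-methylenetetrahydrofuran trans-fused at C7–C8, 3-ketone | C=C1CO[C@@H]2C[C@@H](C)CCC(=O)[C@@](C)(O[Si](CC)(CC)CC)[C@H](O[Si](CC)(CC)CC)[C@@H](O[Si](CC)(CC)CC)[C@@H]12 | intermediate
29 | 2-en-3-yl trimethylsilyl ether of 28 (geometry not defined; formed in the flask) | C=C1CO[C@@H]2C[C@@H](C)CC=C(O[Si](C)(C)C)[C@@](C)(O[Si](CC)(CC)CC)[C@H](O[Si](CC)(CC)CC)[C@@H](O[Si](CC)(CC)CC)[C@@H]12 | intermediate
30 | (1Z)-1-en-3-one of 28 | C=C1CO[C@@H]2C[C@@H](C)/C=C\C(=O)[C@@](C)(O[Si](CC)(CC)CC)[C@H](O[Si](CC)(CC)CC)[C@@H](O[Si](CC)(CC)CC)[C@@H]12 | intermediate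
31 | 1α,2α-epoxy-3-one with the 8α,12-ether | C=C1CO[C@@H]2C[C@@H](C)[C@@H]3O[C@@H]3C(=O)[C@@](C)(O[Si](CC)(CC)CC)[C@H](O[Si](CC)(CC)CC)[C@@H](O[Si](CC)(CC)CC)[C@@H]12 | intermediate
32 | 12-lactol of 31 (C12 not defined; formed in the flask) | C=C1C(O)O[C@@H]2C[C@@H](C)[C@@H]3O[C@@H]3C(=O)[C@@](C)(O[Si](CC)(CC)CC)[C@H](O[Si](CC)(CC)CC)[C@@H](O[Si](CC)(CC)CC)[C@@H]12 | intermediate
33 | 8α,12-lactone (α-methylene-γ-butyrolactone) with 4β,5α,6β-tris(triethylsilyloxy) groups | C=C1C(=O)O[C@@H]2C[C@@H](C)[C@@H]3O[C@@H]3C(=O)[C@@](C)(O[Si](CC)(CC)CC)[C@H](O[Si](CC)(CC)CC)[C@@H](O[Si](CC)(CC)CC)[C@@H]12 | intermediate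
34 | 4β,5α,6β-triol of 33 | C=C1C(=O)O[C@@H]2C[C@@H](C)[C@@H]3O[C@@H]3C(=O)[C@@](C)(O)[C@H](O)[C@@H](O)[C@@H]12 | intermediate
35 | CNP0253228.1: (1S,2S,4S,5R,6S,7S,8R,10R)-5,6-bis[(2E)-but-2-enoyloxy]-1,2-epoxy-4-hydroxy-3-oxogermacr-11(13)-en-12,8-olide | C=C1C(=O)O[C@@H]2C[C@@H](C)[C@@H]3O[C@@H]3C(=O)[C@@](C)(O)[C@H](OC(=O)/C=C/C)[C@@H](OC(=O)/C=C/C)[C@@H]12 | target

Total step count: 24.
Longest linear sequence: 24 steps (1 → 35, steps 1–24); 20 steps from (R)-carvone (steps 5–24).

Steps most likely to fail

Step 21. Hydroperoxide may attack the β-face of the enone, or the intermediate enolate may rotate before ring closure, because the preferred conformation of the ten-membered ring is not known. The fallback sets out from 30 and replaces substrate-controlled conjugate epoxidation by hydroxyl-directed epoxidation. 1,2-Reduction (NaBH4, CeCl3·7H2O, MeOH, −78 °C) gives the 3β-allylic alcohol F1; medium-ring (Z)-cycloalk-2-enols deliver the vanadium-bound peroxide trans to the hydroxyl, which is why the 3β-epimer is the one used. VO(acac)2 and t-BuOOH in CH2Cl2 then give the 1α,2α-epoxy-3β-alcohol F2, and Dess–Martin periodinane (NaHCO3, CH2Cl2) re-forms the ketone, returning to the route at 31.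

Step 20. β-Hydride elimination may give the E-enone, or enolisation of the hindered ketone may be incomplete. The fallback sets out from 28 and uses selenoxide elimination instead of palladium. The silyl enol ether 29 is made as before and treated with PhSeCl (CH2Cl2, −78 °C) to give the 2-(phenylselanyl) ketone F3 (C2 not defined). H2O2 and pyridine in CH2Cl2 at 0 °C oxidise it to the selenoxide F4, whose thermal syn-elimination toward C1 returns to the route at 30; any E isomer can be equilibrated to the Z-enone with a catalytic thiol and amine before the epoxidation.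

Step 18. The ring conformation may override the catalyst and hydride may reach the wrong face of C8, or C3 may be reduced competitively. The fallback sets out from 26 and corrects the configuration by inversion. If reduction gives mainly the 8β-alcohol F5 (it can also be made on purpose with the (R)-catalyst), Mitsunobu esterification with 4-nitrobenzoic acid, PPh3 and diisopropyl azodicarboxylate inverts C8 to the 8α 4-nitrobenzoate F6. Brief methanolysis (K2CO3, MeOH, 0 °C) cleaves the activated aryl ester faster than the allylic benzoate and returns to the route at 27.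

Further compounds

F1 | step 21 | 3β-allylic alcohol from 30 | C=C1CO[C@@H]2C[C@@H](C)/C=C\[C@@H](O)[C@@](C)(O[Si](CC)(CC)CC)[C@H](O[Si](CC)(CC)CC)[C@@H](O[Si](CC)(CC)CC)[C@@H]12
F2 | step 21 | 1α,2α-epoxy-3β-alcohol | C=C1CO[C@@H]2C[C@@H](C)[C@@H]3O[C@@H]3[C@@H](O)[C@@](C)(O[Si](CC)(CC)CC)[C@H](O[Si](CC)(CC)CC)[C@@H](O[Si](CC)(CC)CC)[C@@H]12
F3 | step 20 | 2-(phenylselanyl) ketone from 28 | C=C1CO[C@@H]2C[C@@H](C)CC([Se]c3ccccc3)C(=O)[C@@](C)(O[Si](CC)(CC)CC)[C@H](O[Si](CC)(CC)CC)[C@@H](O[Si](CC)(CC)CC)[C@@H]12
F4 | step 20 | selenoxide of F3 | C=C1CO[C@@H]2C[C@@H](C)CC([Se](=O)c3ccccc3)C(=O)[C@@](C)(O[Si](CC)(CC)CC)[C@H](O[Si](CC)(CC)CC)[C@@H](O[Si](CC)(CC)CC)[C@@H]12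
F5 | step 18 | 8β-alcohol (C8 epimer of 27) | O[C@H]1C[C@@H](C)CCC(=O)[C@@](C)(O[Si](CC)(CC)CC)[C@H](O[Si](CC)(CC)CC)[C@@H](O[Si](CC)(CC)CC)[C@H]1C(COC(=O)c2ccccc2)=C
F6 | step 18 | 8α 4-nitrobenzoate | [O-][N+](=O)c1ccc(cc1)C(=O)O[C@@H]2C[C@@H](C)CCC(=O)[C@@](C)(O[Si](CC)(CC)CC)[C@H](O[Si](CC)(CC)CC)[C@@H](O[Si](CC)(CC)CC)[C@H]2C(COC(=O)c3ccccc3)=C
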